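**Plan**

1. Retrosynthesis: the lactone C(=O)–O bond is cut first, then the C–Br bond (back to a trans-epoxide), then the two ring bonds that flank the C(CH3)=CH unit of the cyclohexa-1,4-diene (back to propyne and an acyclic (E)-diene), then the two C=C bonds of that diene (two Wittig reactions), and last the bond between geranyl C-1 and an acetate carbon.
2. Forward: geranyl acetate becomes a C12 epoxy aldehyde, and a cresol ester becomes a benzyl-substituted acyl ylide. Wittig union and methylenation give the diene, and a cobalt-catalysed [4+2] reaction with propyne builds the carbocycle. Ester cleavage, bromide opening of the epoxide and desilylation follow; macrolactonisation closes the 15-membered ring last, and the phenol is then unmasked.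
3. Stereochemistry: the (S)-carbinol and the (S,S)-epoxide come from two Shi epoxidations with the L-series ketone. The (R)-bromide comes from SN2 inversion of the epoxide next to the retained (S)-tertiary alcohol. The (S)-ring CH comes from the chiral bisphosphine on cobalt.
4. Enabling feature: the 2,5-dimethylcyclohexa-1,4-diene ring. Its two isolated C=C bonds and two sp3 ring carbons are the imprint of an alkyne–diene [4+2] reaction: C(CH3)=CH is propyne, and ring CH2–C(CH3)=C(CH2Ar)–CH(chain) is a 1,2,3-trisubstituted butadiene whose substituted terminus becomes the only ring stereocentre.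

Key step: step 14

Assumption: which enantiomer of the bisphosphine leads the alkyne to the Re face of the substituted diene terminus cannot be predicted with certainty, so (S,S)-BDPP [(2S,4S)-2,4-bis(diphenylphosphino)pentane] stands for the enantiomer that a two-run screen identifies; the L-fructose-derived epoxidation ketone and propyne (cylinder) are taken as purchasable.

**Route**

Step 1
Reactants: 1 geranyl acetate [(2E)-3,7-dimethylocta-2,6-dien-1-yl acetate]
Product: 2 (2E)-5-[(2S)-3,3-dimethyloxiran-2-yl]-3-methylpent-2-en-1-yl acetate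
Conditions: L-fructose-derived diacetonide ketone catalyst of the Shi epoxidation (0.3 equiv), Oxone (2KHSO5·KHSO4·K2SO4), K2CO3, Bu4NHSO4, MeCN/CH2(OMe)2, aq. Na2B4O7 buffer (pH 10.5), 0 °C
Reagents that add atoms: Oxone (active part potassium peroxymonosulfate), [K+].[O-]S(=O)(=O)OO
Why: Shi asymmetric epoxidation; the chiral dioxirane should attack the electron-richer 6,7-olefin (the 2,3-olefin is deactivated by the allylic acetoxy group) through a spiro transition state, and the L-series ketone should give the (S)-epoxide, which fixes the later carbinol centre.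

Step 2
Reactants: 2 (2E)-5-[(2S)-3,3-dimethyloxiran-2-yl]-3-methylpent-2-en-1-yl acetate
Product: 3 (2E,6S)-6-hydroxy-3,7-dimethylocta-2,7-dien-1-yl acetate
Conditions: Al(OiPr)3 (1.5 equiv), toluene, 110 °C
Reagents that add atoms: none
Why: Aluminium-alkoxide-mediated isomerisation of a 2,2-dimethyl epoxide to an allylic alcohol (syn β-elimination); the tertiary C–O bond breaks with loss of a methyl proton, so the secondary C–O bond and its (S) configuration should stay untouched.

Step 3
Reactants: 3 (2E,6S)-6-hydroxy-3,7-dimethylocta-2,7-dien-1-yl acetate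
Product: 4 (2E,6S)-3,7-dimethyl-6-[(triethylsilyl)oxy]octa-2,7-dien-1-yl acetate
Conditions: Et3SiCl, imidazole, DMF, 0 °C to rt
Reagents that add atoms: chlorotriethylsilane, CC[Si](Cl)(CC)CC
Why: Standard silylation of a secondary alcohol; the triethylsilyl ether keeps this hydroxyl from attacking the later epoxide and can be removed by mild acid that leaves an aryl silyl ether alone.

Step 4
Reactants: 4 (2E,6S)-3,7-dimethyl-6-[(triethylsilyl)oxy]octa-2,7-dien-1-yl acetate
Product: 5 (2E,6S)-3,7-dimethyl-6-[(triethylsilyl)oxy]octa-2,7-dien-1-ol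
Conditions: K2CO3 (0.2 equiv), MeOH, 0 °C to rt
Reagents that add atoms: none
Why: Base-catalysed transesterification (methanolysis) of the primary acetate, to which the secondary silyl ether is stable.

Step 5
Reactants: 5 (2E,6S)-3,7-dimethyl-6-[(triethylsilyl)oxy]octa-2,7-dien-1-ol
Product: 6 {[(3S,6E)-8-bromo-2,6-dimethylocta-1,6-dien-3-yl]oxy}triethylsilane
Conditions: CBr4, PPh3, CH2Cl2, 0 °C, used crude
Reagents that add atoms: tetrabromomethane, BrC(Br)(Br)Br
Why: Appel reaction; the primary allylic alcohol should be displaced by bromide at C-1 without allylic transposition or loss of the (E) geometry at this temperature.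

Step 6
Reactants: 6 {[(3S,6E)-8-bromo-2,6-dimethylocta-1,6-dien-3-yl]oxy}triethylsilane; 7 ethyl acetate
Product: 9 ethyl (4E,8S)-5,9-dimethyl-8-[(triethylsilyl)oxy]deca-4,9-dienoate, via lithium enolate of ethyl acetate 8 (not isolated)
Conditions: LiN(i-Pr)2, 7 (3 equiv), THF, −78 °C; then 6, DMPU, −78 to −30 °C
Reagents that add atoms: none
Why: Ester enolate alkylation (SN2) at the primary allylic bromide; it adds the two carbons that become the ring CH and its neighbouring CH2.

Step 7
Reactants: 9 ethyl (4E,8S)-5,9-dimethyl-8-[(triethylsilyl)oxy]deca-4,9-dienoate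
Product: 10 ethyl 3-{(2S,3S)-3-methyl-3-[(3S)-4-methyl-3-[(triethylsilyl)oxy]pent-4-en-1-yl]oxiran-2-yl}propanoate
Conditions: L-fructose-derived diacetonide ketone catalyst of the Shi epoxidation (0.3 equiv), Oxone (2KHSO5·KHSO4·K2SO4), K2CO3, Bu4NHSO4, MeCN/CH2(OMe)2, aq. Na2B4O7 buffer (pH 10.5), 0 °C
Reagents that add atoms: Oxone (active part potassium peroxymonosulfate), [K+].[O-]S(=O)(=O)OO
Why: Shi asymmetric epoxidation; the (E)-trisubstituted olefin should react far faster than the hindered, oxygen-deactivated 1,1-disubstituted isopropenyl group, and the L-series ketone should set both oxirane centres as (S,S) by reagent control.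

Step 8
Reactants: 10 ethyl 3-{(2S,3S)-3-methyl-3-[(3S)-4-methyl-3-[(triethylsilyl)oxy]pent-4-en-1-yl]oxiran-2-yl}propanoate
Product: 11 3-{(2S,3S)-3-methyl-3-[(3S)-4-methyl-3-[(triethylsilyl)oxy]pent-4-en-1-yl]oxiran-2-yl}propanal
Conditions: i-Bu2AlH (1.1 equiv), CH2Cl2, −78 °C; aq. KNaC4H4O6 work-up
Reagents that add atoms: none
Why: Partial reduction of an ester by a dialkylaluminium hydride through a tetrahedral aluminate that is stable at −78 °C; the trisubstituted epoxide should not be opened at this temperature.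

Step 9
Reactants: 12 methyl 4-hydroxy-3-methylbenzoate
Product: 13 methyl 3-methyl-4-[(triisopropylsilyl)oxy]benzoate
Conditions: i-Pr3SiCl, imidazole, DMF, rt
Reagents that add atoms: chlorotriisopropylsilane, CC(C)[Si](Cl)(C(C)C)C(C)C
Why: Standard phenol silylation; the bulky aryl silyl ether should survive ylides, weak bases and protic acid, and falls to buffered fluoride at the end.

Step 10
Reactants: 13 methyl 3-methyl-4-[(triisopropylsilyl)oxy]benzoate
Product: 14 methyl 3-(bromomethyl)-4-[(triisopropylsilyl)oxy]benzoate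
Conditions: NBS, AIBN (cat.), PhCF3, 80 °C
Reagents that add atoms: N-bromosuccinimide, O=C1CCC(=O)N1Br
Why: Wohl–Ziegler radical bromination of the benzylic methyl group; the ester lowers the ring's tendency to ionic bromination.

Step 11
Reactants: 14 methyl 3-(bromomethyl)-4-[(triisopropylsilyl)oxy]benzoate; 15 1-(triphenyl-λ5-phosphanylidene)propan-2-one
Product: 17 methyl 3-[3-oxo-2-(triphenyl-λ5-phosphanylidene)butyl]-4-[(triisopropylsilyl)oxy]benzoate, via phosphonium bromide 16 (not isolated)
Conditions: toluene, 80 °C; then aq. K2CO3, CH2Cl2, rt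
Reagents that add atoms: none
Why: C-Alkylation of a stabilised acyl ylide by a benzylic bromide, then deprotonation of the acidic phosphonium salt; this places the arylmethyl group on the future diene carbon.

Step 12
Reactants: 11 3-{(2S,3S)-3-methyl-3-[(3S)-4-methyl-3-[(triethylsilyl)oxy]pent-4-en-1-yl]oxiran-2-yl}propanal; 17 methyl 3-[3-oxo-2-(triphenyl-λ5-phosphanylidene)butyl]-4-[(triisopropylsilyl)oxy]benzoate
Product: 18 methyl 3-[(2E)-2-acetyl-5-{(2S,3S)-3-methyl-3-[(3S)-4-methyl-3-[(triethylsilyl)oxy]pent-4-en-1-yl]oxiran-2-yl}pent-2-en-1-yl]-4-[(triisopropylsilyl)oxy]benzoate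
Conditions: toluene, 90 °C
Reagents that add atoms: none
Why: Wittig olefination with a stabilised, α-branched acyl ylide; reversible addition should place the aldehyde-derived chain anti to the acetyl group, which gives the (E)-enone needed for an s-cis diene.

Step 13
Reactants: 18 methyl 3-[(2E)-2-acetyl-5-{(2S,3S)-3-methyl-3-[(3S)-4-methyl-3-[(triethylsilyl)oxy]pent-4-en-1-yl]oxiran-2-yl}pent-2-en-1-yl]-4-[(triisopropylsilyl)oxy]benzoate
Product: 19 methyl 3-[(2E)-5-{(2S,3S)-3-methyl-3-[(3S)-4-methyl-3-[(triethylsilyl)oxy]pent-4-en-1-yl]oxiran-2-yl}-2-(prop-1-en-2-yl)pent-2-en-1-yl]-4-[(triisopropylsilyl)oxy]benzoate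
Conditions: Ph3PCH3Br, KOtBu, THF, 0 °C (ylide preformed, no excess base); then 18, 0 °C to rt
Reagents that add atoms: methyltriphenylphosphonium bromide, C[P+](c1ccccc1)(c1ccccc1)c1ccccc1.[Br-]
Why: Wittig methylenation; the non-stabilised ylide should add 1,2 to the ketone faster than to the aryl ester or the epoxide, and the trisubstituted double bond keeps its geometry.

Step 14
Reactants: 19 methyl 3-[(2E)-5-{(2S,3S)-3-methyl-3-[(3S)-4-methyl-3-[(triethylsilyl)oxy]pent-4-en-1-yl]oxiran-2-yl}-2-(prop-1-en-2-yl)pent-2-en-1-yl]-4-[(triisopropylsilyl)oxy]benzoate; 20 propyne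
Product: 21 methyl 3-{[(6S)-2,5-dimethyl-6-(2-{(2S,3S)-3-methyl-3-[(3S)-4-methyl-3-[(triethylsilyl)oxy]pent-4-en-1-yl]oxiran-2-yl}ethyl)cyclohexa-1,4-dien-1-yl]methyl}-4-[(triisopropylsilyl)oxy]benzoate
Conditions: 20 (3 equiv), preformed [(S,S)-BDPP]CoBr (monovalent cobalt, 10 mol %), Na[B(3,5-(CF3)2C6H3)4] (12 mol %), CH2Cl2, 0 °C to rt, sealed tube, argon
Reagents that add atoms: none
Why: The cationic monovalent cobalt bisphosphine fragment binds the s-cis (E)-diene and propyne, oxidative cyclisation joins the unsubstituted diene CH2 terminus to the unsubstituted alkyne CH, and reductive elimination from the allyl(alkenyl)cobalt species joins the chain-bearing diene terminus to the methyl-bearing alkyne carbon, which should give the skipped 1,4-diene directly without double-bond migration. The closest known reaction type is the cobalt-catalysed neutral Diels–Alder reaction of 1,3-dienes with unactivated terminal alkynes, including its enantioselective form with chiral bisphosphines and 1-substituted dienes. The six-membered carbocycle is closed by an intermolecular [4+2] annulation in which both new sigma bonds arise in one catalytic cycle, the C(CH3)=CH unit coming from propyne and the other four ring carbons from the diene. The only new stereocentre, the ring CH that carries the epoxy-alkyl chain, is set by the chiral bisphosphine, which should lead the alkyne to the Re face of that diene terminus (catalyst control, since the nearest existing stereocentre is four bonds away and the acyclic diene has no facial bias of its own). The step needs regioselectivity (methyl next to the ring CH), which the steric difference between the CH2 and CHR diene termini and between the CH and C(CH3) alkyne carbons should secure, in line with the orientation para to a diene C-2 methyl group that bisphosphine–cobalt catalysts generally favour; it needs the (E) geometry from step 12 so that the s-cis conformer is reachable; and it needs chemoselectivity for the single conjugated diene over the isopropenyl group, the ester and the epoxide, for which a zinc-free preformed catalyst is chosen.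

Step 15
Reactants: 21 methyl 3-{[(6S)-2,5-dimethyl-6-(2-{(2S,3S)-3-methyl-3-[(3S)-4-methyl-3-[(triethylsilyl)oxy]pent-4-en-1-yl]oxiran-2-yl}ethyl)cyclohexa-1,4-dien-1-yl]methyl}-4-[(triisopropylsilyl)oxy]benzoate
Product: 22 3-{[(6S)-2,5-dimethyl-6-(2-{(2S,3S)-3-methyl-3-[(3S)-4-methyl-3-[(triethylsilyl)oxy]pent-4-en-1-yl]oxiran-2-yl}ethyl)cyclohexa-1,4-dien-1-yl]methyl}-4-[(triisopropylsilyl)oxy]benzoic acid
Conditions: Me3SnOH (5 equiv), ClCH2CH2Cl, 80 °C, argon; cold aq. KHSO4 (0.01 M) wash
Reagents that add atoms: trimethyltin hydroxide, C[Sn](C)(C)O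
Why: Trimethyltin hydroxide cleavage of a methyl ester under nearly neutral conditions, which should spare the aryl silyl ether that aqueous hydroxide would remove, as well as the alkyl silyl ether and the epoxide.

Step 16
Reactants: 22 3-{[(6S)-2,5-dimethyl-6-(2-{(2S,3S)-3-methyl-3-[(3S)-4-methyl-3-[(triethylsilyl)oxy]pent-4-en-1-yl]oxiran-2-yl}ethyl)cyclohexa-1,4-dien-1-yl]methyl}-4-[(triisopropylsilyl)oxy]benzoic acid
Product: 23 3-{[(6S)-6-[(3R,4S,7S)-3-bromo-4-hydroxy-4,8-dimethyl-7-[(triethylsilyl)oxy]non-8-en-1-yl]-2,5-dimethylcyclohexa-1,4-dien-1-yl]methyl}-4-[(triisopropylsilyl)oxy]benzoic acid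
Conditions: Li2NiBr4 (dilithium tetrabromonickelate, 0.4 M in THF, 3 equiv), THF, 0 °C to rt; pH 7 phosphate work-up
Reagents that add atoms: dilithium tetrabromonickelate, [Li+].[Li+].[Ni+2].[Br-].[Br-].[Br-].[Br-]
Why: SN2 opening of an epoxide by soft bromide at the less substituted oxirane carbon; inversion there should give the (R)-bromide anti to the (S)-tertiary alcohol, whose C–O bond is not touched, and the absence of a strong acid disfavours attack at the tertiary carbon.

Step 17
Reactants: 23 3-{[(6S)-6-[(3R,4S,7S)-3-bromo-4-hydroxy-4,8-dimethyl-7-[(triethylsilyl)oxy]non-8-en-1-yl]-2,5-dimethylcyclohexa-1,4-dien-1-yl]methyl}-4-[(triisopropylsilyl)oxy]benzoic acid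
Product: 24 3-{[(6S)-6-[(3R,4S,7S)-3-bromo-4,7-dihydroxy-4,8-dimethylnon-8-en-1-yl]-2,5-dimethylcyclohexa-1,4-dien-1-yl]methyl}-4-[(triisopropylsilyl)oxy]benzoic acid
Conditions: AcOH/THF/H2O (3:1:1), rt
Reagents that add atoms: none
Why: Acid hydrolysis of a secondary triethylsilyl ether; aryl triisopropylsilyl ethers resist protic acid, and the epoxide is already gone, so the freed hydroxyl cannot cyclise onto it.

Step 18
Reactants: 24 3-{[(6S)-6-[(3R,4S,7S)-3-bromo-4,7-dihydroxy-4,8-dimethylnon-8-en-1-yl]-2,5-dimethylcyclohexa-1,4-dien-1-yl]methyl}-4-[(triisopropylsilyl)oxy]benzoic acid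
Product: 25 O-triisopropylsilyl ether of the target macrolide (15-membered lactone between the benzoic acid and the (S)-carbinol that bears the isopropenyl group)
Conditions: 2-methyl-6-nitrobenzoic anhydride (MNBA, 1.5 equiv), DMAP (3 equiv), Et3N (3 equiv), CH2Cl2, rt, slow addition of 24 to 1 mM final concentration
Reagents that add atoms: none
Why: Shiina macrolactonisation; the mixed anhydride should transfer the acyl group to the only acylable hydroxyl, the secondary allylic alcohol, with retention, while the tertiary alcohol and the silylated phenol cannot compete and the base is too weak to close the bromohydrin.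

Step 19
Reactants: 25 O-triisopropylsilyl ether of the target macrolide
Product: 26 target macrolide CNP0186361.2 [(S)-carbinol ester bearing isopropenyl, (S)-tertiary alcohol, (R)-CHBr, (S)-ring CH, free phenol]
Conditions: Bu4NF, AcOH (1:1), THF, 0 °C
Reagents that add atoms: none
Why: Fluoride cleavage of an aryl silyl ether, buffered with acetic acid so that neither the bromohydrin recloses to the epoxide nor the lactone is opened.

**Compound list**

1 | geranyl acetate | CC(=O)OC/C=C(\C)CCC=C(C)C | starting material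
2 | (2E)-5-[(2S)-3,3-dimethyloxiran-2-yl]-3-methylpent-2-en-1-yl acetate | CC(=O)OC/C=C(\C)CC[C@@H]1OC1(C)C | intermediate
3 | (2E,6S)-6-hydroxy-3,7-dimethylocta-2,7-dien-1-yl acetate | CC(=O)OC/C=C(\C)CC[C@H](O)C(C)=C | intermediate
4 | (2E,6S)-3,7-dimethyl-6-[(triethylsilyl)oxy]octa-2,7-dien-1-yl acetate | CC(=O)OC/C=C(\C)CC[C@H](O[Si](CC)(CC)CC)C(C)=C | intermediate
5 | (2E,6S)-3,7-dimethyl-6-[(triethylsilyl)oxy]octa-2,7-dien-1-ol | OC/C=C(\C)CC[C@H](O[Si](CC)(CC)CC)C(C)=C | intermediate
6 | {[(3S,6E)-8-bromo-2,6-dimethylocta-1,6-dien-3-yl]oxy}triethylsilane | BrC/C=C(\C)CC[C@H](O[Si](CC)(CC)CC)C(C)=C | intermediate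
7 | ethyl acetate | CCOC(C)=O | starting material
8 | lithium enolate of ethyl acetate | C=C(OCC)O[Li] | intermediate (not isolated)
9 | ethyl (4E,8S)-5,9-dimethyl-8-[(triethylsilyl)oxy]deca-4,9-dienoate | CCOC(=O)CC/C=C(\C)CC[C@H](O[Si](CC)(CC)CC)C(C)=C | intermediate
10 | ethyl 3-{(2S,3S)-3-methyl-3-[(3S)-4-methyl-3-[(triethylsilyl)oxy]pent-4-en-1-yl]oxiran-2-yl}propanoate | CCOC(=O)CC[C@@H]1O[C@@]1(C)CC[C@H](O[Si](CC)(CC)CC)C(C)=C | intermediate
11 | 3-{(2S,3S)-3-methyl-3-[(3S)-4-methyl-3-[(triethylsilyl)oxy]pent-4-en-1-yl]oxiran-2-yl}propanal | O=CCC[C@@H]1O[C@@]1(C)CC[C@H](O[Si](CC)(CC)CC)C(C)=C | intermediate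
12 | methyl 4-hydroxy-3-methylbenzoate | COC(=O)c1ccc(O)c(C)c1 | starting material
13 | methyl 3-methyl-4-[(triisopropylsilyl)oxy]benzoate | COC(=O)c1ccc(O[Si](C(C)C)(C(C)C)C(C)C)c(C)c1 | intermediate
14 | methyl 3-(bromomethyl)-4-[(triisopropylsilyl)oxy]benzoate | COC(=O)c1ccc(O[Si](C(C)C)(C(C)C)C(C)C)c(CBr)c1 | intermediate
15 | 1-(triphenyl-λ5-phosphanylidene)propan-2-one | CC(=O)C=P(c1ccccc1)(c1ccccc1)c1ccccc1 | starting material
16 | {1-[5-(methoxycarbonyl)-2-[(triisopropylsilyl)oxy]phenyl]-3-oxobutan-2-yl}triphenylphosphonium bromide | COC(=O)c1ccc(O[Si](C(C)C)(C(C)C)C(C)C)c(CC(C(C)=O)[P+](c2ccccc2)(c2ccccc2)c2ccccc2)c1.[Br-] | intermediate (not isolated)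
17 | methyl 3-[3-oxo-2-(triphenyl-λ5-phosphanylidene)butyl]-4-[(triisopropylsilyl)oxy]benzoate | COC(=O)c1ccc(O[Si](C(C)C)(C(C)C)C(C)C)c(CC(C(C)=O)=P(c2ccccc2)(c2ccccc2)c2ccccc2)c1 | intermediate
18 | methyl 3-[(2E)-2-acetyl-5-{(2S,3S)-3-methyl-3-[(3S)-4-methyl-3-[(triethylsilyl)oxy]pent-4-en-1-yl]oxiran-2-yl}pent-2-en-1-yl]-4-[(triisopropylsilyl)oxy]benzoate | CC(=O)/C(Cc1cc(ccc1O[Si](C(C)C)(C(C)C)C(C)C)C(=O)OC)=C/CC[C@@H]2O[C@@]2(C)CC[C@H](O[Si](CC)(CC)CC)C(C)=C | intermediate
19 | methyl 3-[(2E)-5-{(2S,3S)-3-methyl-3-[(3S)-4-methyl-3-[(triethylsilyl)oxy]pent-4-en-1-yl]oxiran-2-yl}-2-(prop-1-en-2-yl)pent-2-en-1-yl]-4-[(triisopropylsilyl)oxy]benzoate | C=C(C)/C(Cc1cc(ccc1O[Si](C(C)C)(C(C)C)C(C)C)C(=O)OC)=C/CC[C@@H]2O[C@@]2(C)CC[C@H](O[Si](CC)(CC)CC)C(C)=C | intermediate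
20 | propyne | CC#C | starting material
21 | methyl 3-{[(6S)-2,5-dimethyl-6-(2-{(2S,3S)-3-methyl-3-[(3S)-4-methyl-3-[(triethylsilyl)oxy]pent-4-en-1-yl]oxiran-2-yl}ethyl)cyclohexa-1,4-dien-1-yl]methyl}-4-[(triisopropylsilyl)oxy]benzoate | COC(=O)c1ccc(O[Si](C(C)C)(C(C)C)C(C)C)c(CC2=C(C)CC=C(C)[C@@H]2CC[C@@H]3O[C@@]3(C)CC[C@H](O[Si](CC)(CC)CC)C(C)=C)c1 | intermediate
22 | 3-{[(6S)-2,5-dimethyl-6-(2-{(2S,3S)-3-methyl-3-[(3S)-4-methyl-3-[(triethylsilyl)oxy]pent-4-en-1-yl]oxiran-2-yl}ethyl)cyclohexa-1,4-dien-1-yl]methyl}-4-[(triisopropylsilyl)oxy]benzoic acid | OC(=O)c1ccc(O[Si](C(C)C)(C(C)C)C(C)C)c(CC2=C(C)CC=C(C)[C@@H]2CC[C@@H]3O[C@@]3(C)CC[C@H](O[Si](CC)(CC)CC)C(C)=C)c1 | intermediate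
23 | 3-{[(6S)-6-[(3R,4S,7S)-3-bromo-4-hydroxy-4,8-dimethyl-7-[(triethylsilyl)oxy]non-8-en-1-yl]-2,5-dimethylcyclohexa-1,4-dien-1-yl]methyl}-4-[(triisopropylsilyl)oxy]benzoic acid | OC(=O)c1ccc(O[Si](C(C)C)(C(C)C)C(C)C)c(CC2=C(C)CC=C(C)[C@@H]2CC[C@@H](Br)[C@@](C)(O)CC[C@H](O[Si](CC)(CC)CC)C(C)=C)c1 | intermediate
24 | 3-{[(6S)-6-[(3R,4S,7S)-3-bromo-4,7-dihydroxy-4,8-dimethylnon-8-en-1-yl]-2,5-dimethylcyclohexa-1,4-dien-1-yl]methyl}-4-[(triisopropylsilyl)oxy]benzoic acid | OC(=O)c1ccc(O[Si](C(C)C)(C(C)C)C(C)C)c(CC2=C(C)CC=C(C)[C@@H]2CC[C@@H](Br)[C@@](C)(O)CC[C@H](O)C(C)=C)c1 | intermediate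
25 | O-triisopropylsilyl ether of the target macrolide | C=C(C)[C@@H]1CC[C@](C)(O)[C@H](Br)CC[C@H]2C(C)=CCC(C)=C2Cc2cc(ccc2O[Si](C(C)C)(C(C)C)C(C)C)C(=O)O1 | intermediate
26 | target macrolide CNP0186361.2 | C=C(C)[C@@H]1CC[C@](C)(O)[C@H](Br)CC[C@H]2C(C)=CCC(C)=C2Cc2cc(ccc2O)C(=O)O1 | target

**Count and risks**

Total steps: 19. Longest linear sequence: 16 (steps 1 to 8 and 12 to 19).

Step 14 is the most likely to fail. Propyne may insert in the reverse orientation (methyl away from the ring CH), the catalyst may discriminate the two faces of the diene terminus poorly, or the cationic metal may open the trisubstituted epoxide. The fallback sets out from diene 19. A thermal Diels–Alder reaction with ethynyl p-tolyl sulfone (toluene, 80 °C) fixes the orientation by polarisation alone, because the sulfonyl-bearing carbon should bond to the chain-bearing diene terminus. It would give the sulfonyl cyclohexadiene, methyl 3-{[2-methyl-5-(4-methylbenzenesulfonyl)-6-(2-{epoxy chain as in 21}ethyl)cyclohexa-1,4-dien-1-yl]methyl}-4-[(triisopropylsilyl)oxy]benzoate with the ring CH arranged as in 21, F1, together with its epimer at the ring CH, F2, since this cycloaddition has no face control; the two would be separated by preparative HPLC. Nickel-catalysed cross-coupling of the alkenyl sulfone F1 with MeMgBr (Ni(acac)2, divalent nickel, THF, 0 °C, inverse addition to spare the ester) replaces the sulfonyl group by methyl and comes back to the route at 21.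

Step 18 is the second. Acylation of the hindered secondary allylic alcohol may be slow under high dilution, so that oligomerisation competes, and the amine bases may reclose the bromohydrin to the epoxide. The fallback sets out from hydroxy acid 24 and lactonises under acid rather than base through an isolable activated ester. Ethoxyacetylene with [RuCl2(p-cymene)]2 (divalent ruthenium, 2 mol %, toluene, rt) adds only the carboxylic acid and gives the 1-ethoxyvinyl ester of 24, F3. Slow addition of F3 to camphorsulfonic acid (10 mol %) in toluene at 50 °C under high dilution should close the ring by acid-catalysed acyl transfer and comes back to the route at 25.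

Step 12 is the third. The hindered, weakly nucleophilic α-branched acyl ylide may add sluggishly, so that aldol self-condensation of the enolisable aldehyde and erosion of the double-bond geometry take over at long reaction times. The fallback sets out from aldehyde 11 and separates the olefination from the introduction of the arylmethyl group. The unhindered ylide 15 (CH2Cl2, rt) gives (3E)-6-{(2S,3S)-3-methyl-3-[(3S)-4-methyl-3-[(triethylsilyl)oxy]pent-4-en-1-yl]oxiran-2-yl}hex-3-en-2-one, F4. α-Iodination (I2, pyridine, CH2Cl2, 0 °C to rt) gives the (3Z)-3-iodo enone, F5. Negishi coupling of F5 with the benzylic zinc reagent {[5-(methoxycarbonyl)-2-[(triisopropylsilyl)oxy]phenyl]methyl}zinc bromide, F6 (from bromide 14, Zn dust, LiCl, THF), under Pd(PPh3)4 (zerovalent palladium, THF, rt) attaches the arylmethyl group with retention of the double-bond geometry and comes back to the route at 18.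

**Further compounds**

F1 | step 14 | methyl 3-{[2-methyl-5-(4-methylbenzenesulfonyl)-6-(2-{(2S,3S)-3-methyl-3-[(3S)-4-methyl-3-[(triethylsilyl)oxy]pent-4-en-1-yl]oxiran-2-yl}ethyl)cyclohexa-1,4-dien-1-yl]methyl}-4-[(triisopropylsilyl)oxy]benzoate, ring CH as in 21 | COC(=O)c1ccc(O[Si](C(C)C)(C(C)C)C(C)C)c(CC2=C(C)CC=C(S(=O)(=O)c3ccc(C)cc3)[C@@H]2CC[C@@H]4O[C@@]4(C)CC[C@H](O[Si](CC)(CC)CC)C(C)=C)c1
F2 | step 14 | epimer of F1 at the ring CH | COC(=O)c1ccc(O[Si](C(C)C)(C(C)C)C(C)C)c(CC2=C(C)CC=C(S(=O)(=O)c3ccc(C)cc3)[C@H]2CC[C@@H]4O[C@@]4(C)CC[C@H](O[Si](CC)(CC)CC)C(C)=C)c1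
F3 | step 18 | 1-ethoxyvinyl ester of 24 | CCOC(=C)OC(=O)c1ccc(O[Si](C(C)C)(C(C)C)C(C)C)c(CC2=C(C)CC=C(C)[C@@H]2CC[C@@H](Br)[C@@](C)(O)CC[C@H](O)C(C)=C)c1
F4 | step 12 | (3E)-6-{(2S,3S)-3-methyl-3-[(3S)-4-methyl-3-[(triethylsilyl)oxy]pent-4-en-1-yl]oxiran-2-yl}hex-3-en-2-one | CC(=O)/C=C/CC[C@@H]1O[C@@]1(C)CC[C@H](O[Si](CC)(CC)CC)C(C)=C
F5 | step 12 | (3Z)-3-iodo-6-{(2S,3S)-3-methyl-3-[(3S)-4-methyl-3-[(triethylsilyl)oxy]pent-4-en-1-yl]oxiran-2-yl}hex-3-en-2-one | CC(=O)/C(I)=C/CC[C@@H]1O[C@@]1(C)CC[C@H](O[Si](CC)(CC)CC)C(C)=C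
F6 | step 12 | {[5-(methoxycarbonyl)-2-[(triisopropylsilyl)oxy]phenyl]methyl}zinc bromide | COC(=O)c1ccc(O[Si](C(C)C)(C(C)C)C(C)C)c(C[Zn]Br)c1
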